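**Assumption:** the target has no stereocentre and no stereogenic double bond, so it is made as the single achiral compound drawn; 2-iodo-4-methoxybenzoic acid and 1-tridecyne are taken as catalogue items.

**Retrosynthetic overview**
- The keto acid comes from hydroxide opening of the enol lactone of 8-hydroxy-6-methoxy-3-undecylisocoumarin, which unmasks ketone and acid together.
- The 8-hydroxyl comes from a lactone-carbonyl-directed C8–H hydroxylation of 6-methoxy-3-undecylisocoumarin; this C–O bond formation is the key step and is new.
- The isocoumarin comes from 6-endo-dig C–O lactonisation of 4-methoxy-2-(tridec-1-ynyl)benzoic acid, made in the same pot by Sonogashira coupling of 2-iodo-4-methoxybenzoic acid with 1-tridecyne.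
- Ring order: benzene ring A is bought; pyranone ring B is closed in step 1, serves as directing group and mask in step 2, and is opened in step 3.

**Route**

Step 1
Reactants: 1 2-iodo-4-methoxybenzoic acid; 2 1-tridecyne
Product: 4 6-methoxy-3-undecyl-1H-isochromen-1-one, via alkynyl acid 3 (not isolated)
Conditions: Pd/C (10 wt%, 3 mol% Pd), PPh3 (12 mol%), CuI (6 mol%), Et3N (5 equiv), 2 (1.5 equiv), EtOH, 80 °C, 16 h
Reagents that add atoms: none
Why: Tandem Sonogashira coupling and metal-promoted 6-endo-dig addition of the ortho carboxylate to the distal alkyne carbon, a known one-pot isocoumarin synthesis from ortho-iodobenzoic acids in which the protic solvent favours the six-membered lactone over the phthalide.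

Step 2
Reactants: 4 6-methoxy-3-undecyl-1H-isochromen-1-one
Product: 6 8-hydroxy-6-methoxy-3-undecyl-1H-isochromen-1-one, via aryl trifluoroacetate 5 (not isolated)
Conditions: [RuCl2(p-cymene)]2 (2.5 mol%), PhI(OCOCF3)2 (1.5 equiv), TFA/TFAA (3:1), 80 °C, 6 h; then H2O, rt
Reagents that add atoms: [bis(trifluoroacetoxy)iodo]benzene, FC(F)(F)C(=O)OI(OC(=O)C(F)(F)F)c1ccccc1
Why: Proposed new method: the lactone carbonyl oxygen lies in the ring plane beside C8–H and should bind cationic divalent ruthenium, so that carboxylate-assisted C8–H ruthenation gives a five-membered ruthenacycle, PhI(OCOCF3)2 oxidises it to a tetravalent ruthenium trifluoroacetate, and C–O reductive elimination gives aryl trifluoroacetate 5 (hydrolysed on work-up), with C8 the only C–H in reach and the enol lactone shielding ketone and acid from the oxidant; the closest known reaction type is ruthenium-catalysed carbonyl-directed ortho C–H hydroxylation of aryl esters and ketones, including peri C5–H hydroxylation of chromones, which has not been shown with an isocoumarin lactone as the directing group.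

Step 3
Reactants: 6 8-hydroxy-6-methoxy-3-undecyl-1H-isochromen-1-one
Product: 8 2-hydroxy-4-methoxy-6-(2-oxotridecyl)benzoic acid, via dipotassium salt 7 (not isolated)
Conditions: KOH (5 equiv), EtOH/H2O (3:1), degassed, 70 °C, 4 h; then 1 M HCl, 0 °C, to pH 2–3, extraction with EtOAc, crystallisation without heating
Reagents that add atoms: potassium hydroxide, [K+].[OH-]
Why: Saponification of an enol lactone, where hydroxide adds to the lactone carbonyl and the expelled enolate tautomerises irreversibly to the ketone, followed by cold acidification that frees the acid without the heat or dehydrating acid needed for relactonisation or decarboxylation.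

**Compound list**

1 | 2-iodo-4-methoxybenzoic acid | COc1ccc(C(=O)O)c(I)c1 | starting material
2 | 1-tridecyne | CCCCCCCCCCCC#C | starting material
3 | 4-methoxy-2-(tridec-1-yn-1-yl)benzoic acid | CCCCCCCCCCCC#Cc1cc(OC)ccc1C(=O)O | intermediate
4 | 6-methoxy-3-undecyl-1H-isochromen-1-one | CCCCCCCCCCCC1=Cc2cc(OC)ccc2C(=O)O1 | intermediate
5 | 6-methoxy-1-oxo-3-undecyl-1H-isochromen-8-yl trifluoroacetate | CCCCCCCCCCCC1=Cc2cc(OC)cc(OC(=O)C(F)(F)F)c2C(=O)O1 | intermediate
6 | 8-hydroxy-6-methoxy-3-undecyl-1H-isochromen-1-one | CCCCCCCCCCCC1=Cc2cc(OC)cc(O)c2C(=O)O1 | intermediate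
7 | dipotassium 4-methoxy-2-oxido-6-(2-oxotridecyl)benzoate | CCCCCCCCCCCC(=O)Cc1cc(OC)cc([O-])c1C(=O)[O-].[K+].[K+] | intermediate
8 | 2-hydroxy-4-methoxy-6-(2-oxotridecyl)benzoic acid | CCCCCCCCCCCC(=O)Cc1cc(OC)cc(O)c1C(=O)O | target

**Step count and risks**

Total steps: 3. Longest linear sequence: 3 (1 → 4 → 6 → 8).

Steps most likely to fail, most risky first:

1. Step 2 (the proposed new hydroxylation). The lactone may direct too weakly, or the oxidant may attack the C3=C4 enol double bond or the anisole ring. The fallback uses known chemistry and sets out from 1-tridecyne 2 together with purchased methyl 2,6-dihydroxy-4-methoxybenzoate F3. Mono-triflation (Tf2O, 1.05 equiv, pyridine, CH2Cl2, −20 to 0 °C; the second hydroxyl is hydrogen-bonded to the ester) gives methyl 2-hydroxy-4-methoxy-6-{[(trifluoromethyl)sulfonyl]oxy}benzoate F4. Sonogashira coupling with 2 (PdCl2(PPh3)2, CuI, Et3N, DMF, 60 °C) gives methyl 2-hydroxy-4-methoxy-6-(tridec-1-yn-1-yl)benzoate F5. Ester-carbonyl 6-endo-dig cyclisation with loss of methanol (AuCl3, 5 mol%, wet MeCN, 50 °C) comes back to the route at 6. Here the phenol oxygen is bought in place and no C–H oxidation is needed.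

2. Step 1. The free acid may close 5-exo-dig under the basic coupling conditions to give the alkylidene phthalide, which would lead to the wrong ketone regioisomer. The fallback sets out from 1 and separates coupling from ring closure. Esterification (MeI, K2CO3, DMF, rt) gives methyl 2-iodo-4-methoxybenzoate F1. Sonogashira coupling with 2 (PdCl2(PPh3)2, CuI, Et3N, THF, rt) gives methyl 4-methoxy-2-(tridec-1-yn-1-yl)benzoate F2, which cannot cyclise under base. Electrophilic 6-endo-dig cyclisation through the ester carbonyl (AuCl3, 5 mol%, wet MeCN, 50 °C, loss of methanol) comes back at 4.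

3. Step 3. On acidification the keto acid may relactonise to 6, or the 2,6-disubstituted salicylic acid may decarboxylate. The fallback sets out from 6 and avoids aqueous acid altogether. Ring opening with sodium benzyloxide (BnOH, NaH, THF, 50 °C; neutral buffered quench) gives benzyl 2-hydroxy-4-methoxy-6-(2-oxotridecyl)benzoate F6. Hydrogenolysis under neutral conditions (H2, 1 atm, Pd/C, EtOAc, rt) comes back at the target 8.

**Further compounds**

F1 | step 1 | methyl 2-iodo-4-methoxybenzoate | COC(=O)c1ccc(OC)cc1I
F2 | step 1 | methyl 4-methoxy-2-(tridec-1-yn-1-yl)benzoate | CCCCCCCCCCCC#Cc1cc(OC)ccc1C(=O)OC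
F3 | step 2 | methyl 2,6-dihydroxy-4-methoxybenzoate (purchased) | COC(=O)c1c(O)cc(OC)cc1O
F4 | step 2 | methyl 2-hydroxy-4-methoxy-6-{[(trifluoromethyl)sulfonyl]oxy}benzoate | COC(=O)c1c(O)cc(OC)cc1OS(=O)(=O)C(F)(F)F
F5 | step 2 | methyl 2-hydroxy-4-methoxy-6-(tridec-1-yn-1-yl)benzoate | CCCCCCCCCCCC#Cc1cc(OC)cc(O)c1C(=O)OC
F6 | step 3 | benzyl 2-hydroxy-4-methoxy-6-(2-oxotridecyl)benzoate | CCCCCCCCCCCC(=O)Cc1cc(OC)cc(O)c1C(=O)OCc1ccccc1
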